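**Retrosynthetic overview** (ring atoms: C1 angeloyloxy carbon, C2 side-chain carbon, C3 H2, C4 acetoxy carbon, C5 methyl carbon, C6 H2)
1. Endgame: the angelate is put on last; C1–OH comes from a C1 ketone (CBS reduction), itself from a C1 nitro group (Nef); C4–OAc comes from a C4 ketone (L-selectride, axial alcohol).
2. Key disconnection: C1–C6 and C3–C4 are cut together, a Michael–Dieckmann [3+3] annulation of γ-nitro ester 11 (C1–C2–C3 plus the whole side chain) with methyl methacrylate 12 (C4–C5–C6). This is the only ring and it is formed in step 9.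
3. Enabling feature: the two oxygenated ring carbons C1 and C4 stand 1,4, and each is bonded to a ring CH2 (C6, C3) belonging to the other half. C1 can therefore be a nitronate carbon attacking the acrylate terminus C6, and C4 an ester carbonyl acylated by the ester α-carbon C3.
4. Fragment 11 comes from organocatalytic nitromethane addition to enal 8 (sets C2), which comes from aldehyde 7, from keto ester 4 (Negishi acylation, CBS reduction for the side-chain carbinol), from methyl (2S)-3-bromo-2-methylpropanoate (side-chain methyl centre).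
5. Stereocontrol in the ring: C2 is the fixed anchor; C5 follows by equilibration; C4 and C1 are set by reagent-controlled hydride deliveries.

Key step: step 9

Remark: the 2-methylbut-2-enoate is read from the SMILES as the Z isomer (angelate).

**Step 1**
Reactants: 1 methyl (2S)-3-bromo-2-methylpropanoate; 2 3-methylbut-2-enoyl chloride
Product: 4 methyl (2R)-2,6-dimethyl-4-oxohept-5-enoate, via alkylzinc bromide 3 (not isolated)
Conditions: Zn dust, I2 (5 mol%), DMA, 70 °C; then 2, Pd(PPh3)4 (3 mol%), THF, 0 °C to rt
Reagents that add atoms: none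
Why: Zinc insertion gives a configurationally stable β-zincio ester that should undergo Negishi acylation (zerovalent palladium) with the acid chloride; the stereocentre is not touched (the descriptor changes only through CIP priorities).

**Step 2**
Reactants: 4
Product: 5 methyl (2R,4R)-4-hydroxy-2,6-dimethylhept-5-enoate
Conditions: (S)-Me-CBS oxazaborolidine [(S)-1-methyl-3,3-diphenyltetrahydro-1H,3H-pyrrolo[1,2-c][1,3,2]oxazaborole] (20 mol%), catecholborane, toluene, −78 °C
Reagents that add atoms: none
Why: Corey–Bakshi–Shibata reduction with the alkenyl group as the large substituent should give the (R)-carbinol under catalyst control; catecholborane at low temperature avoids hydroboration of the alkene and reduction of the ester.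

**Step 3**
Reactants: 5
Product: 6 methyl (2R,4R)-4-[(tert-butyldimethylsilyl)oxy]-2,6-dimethylhept-5-enoate
Conditions: TBSOTf, 2,6-lutidine, CH2Cl2, −78 °C (crude 5 used at once)
Reagents that add atoms: tert-butyldimethylsilyl trifluoromethanesulfonate, CC(C)(C)[Si](C)(C)OS(=O)(=O)C(F)(F)F
Why: Fast silylation of the secondary allylic alcohol forestalls γ-lactonisation and gives a protecting group that survives the basic steps to come.

**Step 4**
Reactants: 6
Product: 7 (2R,4R)-4-[(tert-butyldimethylsilyl)oxy]-2,6-dimethylhept-5-enal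
Conditions: DIBAL-H (i-Bu2AlH, 1.1 equiv), CH2Cl2, −78 °C; Rochelle salt work-up
Reagents that add atoms: none
Why: Partial reduction of the methyl ester stops at the tetrahedral aluminium hemiacetal at −78 °C and should release the α-branched aldehyde without epimerisation (used directly).

**Step 5**
Reactants: 7
Product: 8 (2E,4R,6R)-6-[(tert-butyldimethylsilyl)oxy]-4,8-dimethylnona-2,7-dienal
Conditions: Ph3P=CHCHO, toluene, 60 °C
Reagents that add atoms: (triphenylphosphoranylidene)acetaldehyde, O=CC=P(c1ccccc1)(c1ccccc1)c1ccccc1
Why: Wittig olefination with the stabilised, weakly basic ylide should give the E-enal and leave the α-stereocentre intact.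

**Step 6**
Reactants: 8
Product: 9 (3S,4R,6R)-6-[(tert-butyldimethylsilyl)oxy]-4,8-dimethyl-3-(nitromethyl)non-7-enal
Conditions: MeNO2 (5 equiv), (S)-2-[diphenyl(trimethylsilyloxy)methyl]pyrrolidine (10 mol%), PhCO2H (10 mol%), MeOH, rt
Reagents that add atoms: nitromethane, C[N+](=O)[O-]
Why: Iminium-ion-catalysed Michael addition of the Hayashi type; nitromethane should add to the face of the E-iminium ion opposite the diphenyl(silyloxy)methyl group, which corresponds to 3S (the future ring C2), with catalyst control expected to override the neighbouring C4 centre.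

**Step 7**
Reactants: 9
Product: 10 (3S,4R,6R)-6-[(tert-butyldimethylsilyl)oxy]-4,8-dimethyl-3-(nitromethyl)non-7-enoic acid
Conditions: NaClO2, NaH2PO4, 2-methyl-2-butene, t-BuOH/H2O, 0 °C to rt
Reagents that add atoms: sodium chlorite, [Na+].[O-]Cl=O
Why: Pinnick oxidation is selective for the aldehyde; the excess scavenger alkene protects the trisubstituted alkene from hypochlorite, and no stereocentre is touched.

**Step 8**
Reactants: 10
Product: 11 methyl (3S,4R,6R)-6-[(tert-butyldimethylsilyl)oxy]-4,8-dimethyl-3-(nitromethyl)non-7-enoate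
Conditions: TMSCHN2, toluene/MeOH (4:1), 0 °C
Reagents that add atoms: (trimethylsilyl)diazomethane, C[Si](C)(C)C=[N+]=[N-]
Why: Non-basic methyl esterification of the acid, which avoids O-alkylation of the nitro group.

**Step 9**
Reactants: 11; 12 methyl methacrylate
Product: 14 methyl (3S,5R,6R)-6-[(2R,4R)-4-[(tert-butyldimethylsilyl)oxy]-6-methylhept-5-en-2-yl]-3-methyl-5-nitro-2-oxocyclohexane-1-carboxylate (C1 epimers and enol tautomer), via Michael adduct 13 (not isolated)
Conditions: 12 (1.3 equiv), DBU (1,8-diazabicyclo[5.4.0]undec-7-ene, 0.5 equiv), THF, rt to 40 °C; then KOtBu (3 equiv), 0 °C to rt; AcOH quench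
Reagents that add atoms: none
Why: DBU forms the nitronate of 11, which adds to the β-carbon of methyl methacrylate (nitro-Michael addition, new C1–C6 bond) to give pimelate 13; KOtBu then drives a Dieckmann condensation in which the C3 ester enolate acylates the methacrylate-derived ester carbon (new C3–C4 bond), the whole being a Michael–Dieckmann [3+3] annulation of the kind used to make 4-nitrocyclohexanones from nitroalkanes and acrylates. The ring closes by 6-exo-trig attack of the enolate carbon on the ester carbonyl; the other Dieckmann mode (C5 onto the other ester) would give a β-keto ester with a quaternary, non-enolisable carbon and is reversible under alkoxide, so only the regiochemistry shown is drained off as the stabilised enolate. The preset C2 is not acidic and serves as the anchor; C1 (α to nitro) and C5 (α to the ketone) are epimerisable and should settle, at the latest in step 10, with nitro and methyl equatorial, that is trans to the C2 side chain, while C3 is an enol(ate) carbon. The step needs chemoselective deprotonation (the nitro group is far more acidic than either ester) and a single conjugate addition, which the hindered secondary nitronate formed after the first addition and the modest electrophilicity of an α-methyl acrylate should secure.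

**Step 10**
Reactants: 14
Product: 15 (2S,4R,5S)-5-[(2R,4R)-4-[(tert-butyldimethylsilyl)oxy]-6-methylhept-5-en-2-yl]-2-methyl-4-nitrocyclohexan-1-one
Conditions: LiCl, H2O, DMSO, 130 °C; then Et3N (cat.), MeOH, rt
Reagents that add atoms: none
Why: Krapcho dealkoxycarbonylation (chloride attack on the methyl group, then decarboxylation of the β-keto carboxylate) removes the activating ester; the amine equilibration should place the C5 methyl (ring numbering) and the nitro group equatorial relative to the fixed C2 centre.

**Step 11**
Reactants: 15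
Product: 16 (1R,2S,4R,5S)-5-[(2R,4R)-4-[(tert-butyldimethylsilyl)oxy]-6-methylhept-5-en-2-yl]-2-methyl-4-nitrocyclohexan-1-ol
Conditions: LiB(sec-Bu)3H (L-selectride, 2.2 equiv), THF, −78 °C; aq. NH4Cl
Reagents that add atoms: none
Why: The bulky hydride should attack the ketone from the equatorial direction (steric approach control, as with 2-methylcyclohexanone), giving the axial alcohol cis to the equatorial methyl; this sets ring C4.

**Step 12**
Reactants: 16
Product: 18 (2S,4R,5S)-2-[(2R,4R)-4-[(tert-butyldimethylsilyl)oxy]-6-methylhept-5-en-2-yl]-4-hydroxy-5-methylcyclohexan-1-one, via sodium nitronate 17 (not isolated)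
Conditions: NaOMe, MeOH, 0 °C; then aq. TiCl3, NH4OAc, THF/H2O, 0 °C to rt
Reagents that add atoms: water, O
Why: Nef reaction in the McMurry variant: the nitronate is reduced by trivalent titanium to the imine, which hydrolyses at about pH 5 to the ketone; the C2 centre, now α to the carbonyl, carries its large substituent equatorially, which is the thermodynamic arrangement.

**Step 13**
Reactants: 18
Product: 19 (2S,4R,5S)-4-hydroxy-2-[(2R,4R)-4-hydroxy-6-methylhept-5-en-2-yl]-5-methylcyclohexan-1-one
Conditions: HF·pyridine, pyridine, THF, 0 °C to rt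
Reagents that add atoms: none
Why: Buffered fluoride cleavage of the silyl ether should free the allylic alcohol without ionising it.

**Step 14**
Reactants: 19
Product: 20 (1R,2S,5S)-5-[(2R,4R)-4-(acetyloxy)-6-methylhept-5-en-2-yl]-2-methyl-4-oxocyclohexyl acetate
Conditions: Ac2O, pyridine, 4-(dimethylamino)pyridine (5 mol%), CH2Cl2, rt
Reagents that add atoms: acetic anhydride, CC(=O)OC(C)=O
Why: Nucleophile-catalysed acylation esterifies both secondary hydroxyls (the axial ring alcohol and the allylic one) in one operation, with retention at both carbons.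

**Step 15**
Reactants: 20
Product: 21 (1R,2S,4R,5S)-5-[(2R,4R)-4-(acetyloxy)-6-methylhept-5-en-2-yl]-4-hydroxy-2-methylcyclohexyl acetate
Conditions: (S)-Me-CBS oxazaborolidine (0.5 equiv), catecholborane, toluene, −78 to −40 °C
Reagents that add atoms: none
Why: Corey–Bakshi–Shibata reduction with the branched C2 side of the ketone as the large group should give the (R)-carbinol at ring C1, the equatorial alcohol trans to the side chain; this is also the sense of axial attack by a small hydride, so catalyst and substrate are matched, and the acetates and the alkene are left alone.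

**Step 16**
Reactants: 21; 22 angelic acid [(2Z)-2-methylbut-2-enoic acid]
Product: 23 (1R,2S,4R,5S)-4-(acetyloxy)-2-[(2R,4R)-4-(acetyloxy)-6-methylhept-5-en-2-yl]-5-methylcyclohexyl (2Z)-2-methylbut-2-enoate (CNP0286954.1)
Conditions: 22, 2,4,6-trichlorobenzoyl chloride, Et3N, toluene, rt; then 21, toluene, 75 °C
Reagents that add atoms: none
Why: Yamaguchi esterification through the mixed anhydride, run without a nucleophilic catalyst, is the established way to make angelates without Z-to-E isomerisation; the carbinol configuration is retained.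

**Compound list**
1 | methyl (2S)-3-bromo-2-methylpropanoate | COC(=O)[C@H](C)CBr | starting material
2 | 3-methylbut-2-enoyl chloride | CC(C)=CC(Cl)=O | starting material
3 | [(2S)-3-methoxy-2-methyl-3-oxopropyl]zinc bromide | COC(=O)[C@H](C)C[Zn]Br | intermediate
4 | methyl (2R)-2,6-dimethyl-4-oxohept-5-enoate | COC(=O)[C@H](C)CC(=O)C=C(C)C | intermediate
5 | methyl (2R,4R)-4-hydroxy-2,6-dimethylhept-5-enoate | COC(=O)[C@H](C)C[C@H](C=C(C)C)O | intermediate
6 | methyl (2R,4R)-4-[(tert-butyldimethylsilyl)oxy]-2,6-dimethylhept-5-enoate | COC(=O)[C@H](C)C[C@H](C=C(C)C)O[Si](C)(C)C(C)(C)C | intermediate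
7 | (2R,4R)-4-[(tert-butyldimethylsilyl)oxy]-2,6-dimethylhept-5-enal | O=C[C@H](C)C[C@H](C=C(C)C)O[Si](C)(C)C(C)(C)C | intermediate
8 | (2E,4R,6R)-6-[(tert-butyldimethylsilyl)oxy]-4,8-dimethylnona-2,7-dienal | O=C/C=C/[C@H](C)C[C@H](C=C(C)C)O[Si](C)(C)C(C)(C)C | intermediate
9 | (3S,4R,6R)-6-[(tert-butyldimethylsilyl)oxy]-4,8-dimethyl-3-(nitromethyl)non-7-enal | O=CC[C@H](C[N+](=O)[O-])[C@H](C)C[C@H](C=C(C)C)O[Si](C)(C)C(C)(C)C | intermediate
10 | (3S,4R,6R)-6-[(tert-butyldimethylsilyl)oxy]-4,8-dimethyl-3-(nitromethyl)non-7-enoic acid | OC(=O)C[C@H](C[N+](=O)[O-])[C@H](C)C[C@H](C=C(C)C)O[Si](C)(C)C(C)(C)C | intermediate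
11 | methyl (3S,4R,6R)-6-[(tert-butyldimethylsilyl)oxy]-4,8-dimethyl-3-(nitromethyl)non-7-enoate | COC(=O)C[C@H](C[N+](=O)[O-])[C@H](C)C[C@H](C=C(C)C)O[Si](C)(C)C(C)(C)C | intermediate
12 | methyl methacrylate (methyl 2-methylprop-2-enoate) | C=C(C)C(=O)OC | starting material
13 | dimethyl (5S)-5-[(2R,4R)-4-[(tert-butyldimethylsilyl)oxy]-6-methylhept-5-en-2-yl]-2-methyl-4-nitroheptanedioate (epimers at C2 and C4) | COC(=O)C(C)CC([N+](=O)[O-])[C@@H](CC(=O)OC)[C@H](C)C[C@H](C=C(C)C)O[Si](C)(C)C(C)(C)C | intermediate
14 | methyl (3S,5R,6R)-6-[(2R,4R)-4-[(tert-butyldimethylsilyl)oxy]-6-methylhept-5-en-2-yl]-3-methyl-5-nitro-2-oxocyclohexane-1-carboxylate (C1 epimers, enol tautomer) | [O-][N+](=O)[C@@H]1C[C@H](C)C(=O)C(C(=O)OC)[C@H]1[C@H](C)C[C@H](C=C(C)C)O[Si](C)(C)C(C)(C)C | intermediate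
15 | (2S,4R,5S)-5-[(2R,4R)-4-[(tert-butyldimethylsilyl)oxy]-6-methylhept-5-en-2-yl]-2-methyl-4-nitrocyclohexan-1-one | [O-][N+](=O)[C@@H]1C[C@H](C)C(=O)C[C@H]1[C@H](C)C[C@H](C=C(C)C)O[Si](C)(C)C(C)(C)C | intermediate
16 | (1R,2S,4R,5S)-5-[(2R,4R)-4-[(tert-butyldimethylsilyl)oxy]-6-methylhept-5-en-2-yl]-2-methyl-4-nitrocyclohexan-1-ol | [O-][N+](=O)[C@@H]1C[C@H](C)[C@H](O)C[C@H]1[C@H](C)C[C@H](C=C(C)C)O[Si](C)(C)C(C)(C)C | intermediate
17 | sodium {(2S,4R,5S)-2-[(2R,4R)-4-[(tert-butyldimethylsilyl)oxy]-6-methylhept-5-en-2-yl]-4-hydroxy-5-methylcyclohexylidene}azinate (sodium nitronate of 16) | [Na+].[O-][N+]([O-])=C1C[C@H](C)[C@H](O)C[C@H]1[C@H](C)C[C@H](C=C(C)C)O[Si](C)(C)C(C)(C)C | intermediate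
18 | (2S,4R,5S)-2-[(2R,4R)-4-[(tert-butyldimethylsilyl)oxy]-6-methylhept-5-en-2-yl]-4-hydroxy-5-methylcyclohexan-1-one | O=C1C[C@H](C)[C@H](O)C[C@H]1[C@H](C)C[C@H](C=C(C)C)O[Si](C)(C)C(C)(C)C | intermediate
19 | (2S,4R,5S)-4-hydroxy-2-[(2R,4R)-4-hydroxy-6-methylhept-5-en-2-yl]-5-methylcyclohexan-1-one | O=C1C[C@H](C)[C@H](O)C[C@H]1[C@H](C)C[C@H](C=C(C)C)O | intermediate
20 | (1R,2S,5S)-5-[(2R,4R)-4-(acetyloxy)-6-methylhept-5-en-2-yl]-2-methyl-4-oxocyclohexyl acetate | O=C1C[C@H](C)[C@H](OC(C)=O)C[C@H]1[C@H](C)C[C@H](C=C(C)C)OC(C)=O | intermediate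
21 | (1R,2S,4R,5S)-5-[(2R,4R)-4-(acetyloxy)-6-methylhept-5-en-2-yl]-4-hydroxy-2-methylcyclohexyl acetate | O[C@@H]1C[C@H](C)[C@H](OC(C)=O)C[C@H]1[C@H](C)C[C@H](C=C(C)C)OC(C)=O | intermediate
22 | angelic acid [(2Z)-2-methylbut-2-enoic acid] | C/C=C(/C)C(=O)O | starting material
23 | (1R,2S,4R,5S)-4-(acetyloxy)-2-[(2R,4R)-4-(acetyloxy)-6-methylhept-5-en-2-yl]-5-methylcyclohexyl (2Z)-2-methylbut-2-enoate | C/C=C(/C)C(=O)O[C@@H]1C[C@H](C)[C@H](OC(C)=O)C[C@H]1[C@H](C)C[C@H](C=C(C)C)OC(C)=O | target

**Step count and risks**
Total step count: 16. Longest linear sequence: 16 steps (1 to 23).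

Steps most likely to fail:

Step 9 (key step). The cascade may stall after the conjugate addition, because the Dieckmann closure has to run on a nitronate–enolate dianion. The alkoxide may also start anionic oligomerisation of the methacrylate, or erode the C2 anchor through reversible Michael chemistry of the β-keto ester enolate. The fallback sets out from 11 and 12 and comes back at 14. The two bonds would be made in separate operations: the Michael adduct 13 is isolated after the DBU stage, and the acyl C–C bond is then closed by a titanium-mediated Dieckmann condensation of the Tanabe type (TiCl4, Bu3N, CH2Cl2, −78 to 0 °C). In this closure a titanium ester enolate forms at the unbranched C3 methylene under Lewis-acidic soft enolisation, without alkoxide and without a free dianion, and the product is held as its titanium chelate until work-up. This replaces the equilibrating anionic cascade by a stepwise, kinetically controlled closure and makes no compound outside the list (F0).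

Step 6. The secondary amine can convert the γ-branched enal into a dienamine, which would scramble the side-chain methyl centre, and catalyst and substrate may be mismatched in the facial sense. The fallback sets out from 7 and comes back at 9, and moves the amine activation from the chiral partner to a simple one. Aldehyde 7 is condensed with nitromethane (Et3N cat., 0 °C) to the nitro aldol F1, which is dehydrated (MsCl, Et3N, CH2Cl2, 0 °C) to the E-nitroalkene F2. Acetaldehyde is then added to F2 under enamine catalysis with the same (S)-2-[diphenyl(trimethylsilyloxy)methyl]pyrrolidine (1,4-dioxane, rt). The nitroalkene is not converted into an iminium or dienamine species, and the known facial sense of this catalyst in aldehyde–nitroalkene additions should again give the 3S centre of 9.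

Step 15. Hydride delivery to the C1 ketone may show insufficient facial selectivity if the matched relation between catalyst and substrate is weaker than expected. The fallback sets out from 20 and comes back at 21, and replaces direct formation of the equatorial alcohol by the reliable formation of its epimer followed by inversion. L-selectride (THF, −78 °C) should attack equatorially and give the axial alcohol F3. Mitsunobu reaction with chloroacetic acid (PPh3, DIAD, toluene, 0 °C to rt) inverts C1 to the equatorial chloroacetate F4. The chloroacetyl group is then removed selectively in the presence of the two acetates (thiourea, NaHCO3, EtOH, 50 °C) to give 21.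

**Further compounds**
F0 | step 9 | none | none
F1 | step 6 | (3R,5R)-5-[(tert-butyldimethylsilyl)oxy]-3,7-dimethyl-1-nitrooct-6-en-2-ol (C2 epimers) | [O-][N+](=O)CC(O)[C@H](C)C[C@H](C=C(C)C)O[Si](C)(C)C(C)(C)C
F2 | step 6 | (1E,3R,5R)-5-[(tert-butyldimethylsilyl)oxy]-3,7-dimethyl-1-nitroocta-1,6-diene | [O-][N+](=O)/C=C/[C@H](C)C[C@H](C=C(C)C)O[Si](C)(C)C(C)(C)C
F3 | step 15 | (1R,2S,4S,5S)-5-[(2R,4R)-4-(acetyloxy)-6-methylhept-5-en-2-yl]-4-hydroxy-2-methylcyclohexyl acetate | O[C@H]1C[C@H](C)[C@H](OC(C)=O)C[C@H]1[C@H](C)C[C@H](C=C(C)C)OC(C)=O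
F4 | step 15 | (1R,2S,4R,5S)-4-(acetyloxy)-2-[(2R,4R)-4-(acetyloxy)-6-methylhept-5-en-2-yl]-5-methylcyclohexyl 2-chloroacetate | ClCC(=O)O[C@@H]1C[C@H](C)[C@H](OC(C)=O)C[C@H]1[C@H](C)C[C@H](C=C(C)C)OC(C)=O
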